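**Retrosynthetic overview**
1. Feature used: the C18 oxygen sits on the α face of ring A at C4, next to C5, and C9 of ring B carries the carbon C11. An ester link C18–O–C11(=O) can therefore tie a C8≡C9 alkyne (C17 as its methyl) to a ring A diene C10=C5–C6=C7.
2. Late stage: C12–C13 by B-alkyl Suzuki–Miyaura coupling with a (Z)-3-iodobut-2-enoate; C12 by methylenation of the C11 aldehyde; C8=C17 and C9–H by photodeconjugation of the C8=C9 ester; C6–OH and C5–H by α-face hydroboration of C5=C6.
3. Key disconnection: C9–C10 and C7–C8 by a type 2 intramolecular Diels–Alder reaction of the C18 but-2-ynoate, which closes ring B and a bridging seven-membered lactone and relays C4 to the quaternary C10.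
4. Precursor: ring A from 2,6-dimethylcyclohexanone; C4 by decarboxylative asymmetric allylation, the allyl group trimmed to C18–OH, C6–C7 by vinyl coupling of the enol triflate.
5. Ring order: ring A (bought), then ring B together with the lactone (step 8); the lactone is opened in step 9.

Key step: step 8

Remark: labdane numbering is used (decalin C1–C10, C11 on C9, C17 on C8, C18 = CH2O on the α face of C4, C19 = 4β-methyl, C20 = 10β-methyl; α is the face opposite C20). It is assumed that the (S)-configured PHOX ligand gives the 2S ketone, by analogy with the enol carbonate of 2-methylcyclohexanone.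

**Route**

Step 1
Reactants: 1 2,6-dimethylcyclohexanone
Product: 3 allyl 2,6-dimethylcyclohex-1-en-1-yl carbonate, via lithium 2,6-dimethylcyclohex-1-en-1-olate 2 (not isolated)
Conditions: LiN(SiMe3)2, TMEDA, THF, 0 °C; allyl chloroformate, −78 °C → rt
Reagents that add atoms: allyl chloroformate, C=CCOC(=O)Cl
Why: Deprotonation gives the tetrasubstituted enolate (both α-positions are equivalent), which the hard chloroformate acylates on oxygen (enol carbonate formation).

Step 2
Reactants: 3 allyl enol carbonate
Product: 4 (2S)-2-allyl-2,6-dimethylcyclohexanone (C6 epimers)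
Conditions: Pd2(dba)3 (2.5 mol%), (S)-t-Bu-PHOX (6 mol%), THF, 25 °C
Reagents that add atoms: none
Why: Decarboxylative asymmetric allylic alkylation (enantioselective Tsuji allylation): loss of CO2 gives a π-allylpalladium enolate that recombines inside the chiral P,N-ligand sphere, so the ligand sets the quaternary centre C4; the C6 epimers do not matter because C6 becomes sp2 in step 4.

Step 3
Reactants: 4 allyl ketone
Product: 5 (2S)-2,6-dimethyl-2-[(E)-prop-1-en-1-yl]cyclohexanone (C6 epimers)
Conditions: PdCl2(MeCN)2 (5 mol%), toluene, 60 °C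
Reagents that add atoms: none
Why: Catalysed alkene isomerisation moves the terminal double bond by one position, stops at the quaternary carbon and should give the more stable E-propenyl group without touching C4.

Step 4
Reactants: 5 propenyl ketone
Product: 7 (6S)-2,6-dimethyl-6-[(E)-prop-1-en-1-yl]cyclohex-1-en-1-yl trifluoromethanesulfonate, via potassium enolate 6 (not isolated)
Conditions: KN(SiMe3)2, THF, −78 → 0 °C; PhNTf2, −78 °C → rt
Reagents that add atoms: N-phenylbis(trifluoromethanesulfonimide), O=S(=O)(N(c1ccccc1)S(=O)(=O)C(F)(F)F)C(F)(F)F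
Why: C6–H is the only enolisable hydrogen, so O-sulfonylation of the enolate (enol triflate formation) gives a single tetrasubstituted alkenyl triflate and removes the C6 stereocentre.

Step 5
Reactants: 7 enol triflate
Product: 9 (6S)-6-(hydroxymethyl)-2,6-dimethylcyclohex-1-en-1-yl trifluoromethanesulfonate, via ozonide 8 (not isolated)
Conditions: O3, CH2Cl2, −78 °C (Sudan red 7B end point); NaBH4, EtOH, −78 °C → rt
Reagents that add atoms: ozone, [O-][O+]=O
Why: Ozonolysis with reductive work-up: the electron-poor, fully substituted alkenyl triflate should react with electrophilic ozone far more slowly than the 1,2-dialkyl alkene, and borohydride reduces the ozonide to the C18 alcohol while the triflate and C4 stay intact.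

Step 6
Reactants: 9 hydroxymethyl enol triflate; 10 potassium vinyltrifluoroborate
Product: 11 [(1R)-1,3-dimethyl-2-vinylcyclohex-2-en-1-yl]methanol
Conditions: PdCl2(dppf) (5 mol%), Cs2CO3, THF/H2O (10:1), 70 °C
Reagents that add atoms: none
Why: Suzuki–Miyaura coupling of an alkenyl triflate with a vinyltrifluoroborate brings in C6–C7 at the fixed ring position and tolerates the free neopentyl alcohol.

Step 7
Reactants: 11 diene alcohol; 12 but-2-ynoic acid
Product: 13 [(1R)-1,3-dimethyl-2-vinylcyclohex-2-en-1-yl]methyl but-2-ynoate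
Conditions: DCC, DMAP (cat.), CH2Cl2, 0 °C
Reagents that add atoms: none
Why: Steglich esterification of the neopentyl alcohol; low temperature and catalytic DMAP keep the ynoate from isomerising to the allenoate.

Step 8
Reactants: 13 C18 but-2-ynoate of the ring A vinylcyclohexene
Product: 14 tricyclic lactone: 18→11 lactone of 18-hydroxy-12,13,14,15,16-pentanorlabda-5,8-dien-11-oic acid (C19 and C20 both β; lactone bridge on the α face)
Conditions: 1,2-dichlorobenzene (0.005 M), BHT (cat.), 180 °C, sealed tube, Ar
Reagents that add atoms: none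
Why: Proposed new method: on heating, the s-cis conformer of the C10=C5–C6=C7 diene and the tethered ynoate should combine in a concerted, asynchronous [4+2] cycloaddition (diene HOMO, ynoate LUMO) in which the unhindered C7–C8 bond runs ahead of the C9–C10 bond; the closest known reactions are type 2 intramolecular Diels–Alder reactions of 2-tethered butadienes with alkyne dienophiles, which give bridgehead dienes, and the bimolecular addition of acetylenic esters to 1-vinyl-2,6,6-trimethylcyclohexene. Ring B closes as a cyclohexa-1,4-diene by the cycloaddition itself, and the seven-membered lactone closes in the bridged (type 2) mode as the C4–C18–O–C11 tether becomes the four-atom bridge of a bicyclo[4.3.1] unit with bridgehead alkenes at C5 and C9. The new quaternary centre C10 is controlled by C4 through the tether: C18 lies on the α face of ring A and its four-atom link lets C9 reach C10 only from that face, so C20 ends up β, cis to C19. The step needs regioselectivity (C9 to C10, not to C7), which the short tether enforces and the ynoate polarisation (β-carbon C8 to the unsubstituted terminus C7) supports. It must also outrun the [1,5]-hydrogen shift of the diene and bimolecular addition, hence high dilution, a radical inhibitor and the lowest workable temperature. The disfavoured ester rotamer needed in the transition state and the strain of the bridgehead diene are the cost, set against the entropic gain of tethering an otherwise sluggish tetrolate.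

Step 9
Reactants: 14 tricyclic lactone
Product: 15 methyl 18-hydroxy-12,13,14,15,16-pentanorlabda-5,8-dien-11-oate
Conditions: K2CO3 (0.2 equiv), MeOH, 0 °C → rt
Reagents that add atoms: methanol, CO
Why: Base-catalysed transesterification (methanolysis) is driven by relief of the bridgehead-alkene strain of the twisted lactone and frees C18–OH; the mild base should leave the skipped diene in place and no stereocentre is touched.

Step 10
Reactants: 15 hydroxy ester
Product: 16 methyl 18-(triethylsilyloxy)-12,13,14,15,16-pentanorlabda-5,8-dien-11-oate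
Conditions: TESCl, imidazole, CH2Cl2, 0 °C
Reagents that add atoms: chlorotriethylsilane, CC[Si](Cl)(CC)CC
Why: Silyl ether formation on the primary alcohol gives a C18 protecting group that is transparent at 254 nm and stable to borane and hydride.

Step 11
Reactants: 16 diene ester
Product: 18 methyl 6α-hydroxy-18-(triethylsilyloxy)-12,13,14,15,16-pentanorlabd-8-en-11-oate (5α-H), via C6 alkylborane 17 (not isolated)
Conditions: BH3·THF, THF, 0 °C → rt; NaOH, H2O2, 0 °C
Reagents that add atoms: hydrogen peroxide, OO
Why: Hydroboration–oxidation: borane should select the trisubstituted C5=C6 over the tetrasubstituted, ester-deactivated C8=C9 and add boron to C6 and hydrogen to C5 syn from the α face, because the β face is screened by the syn-axial C19 and C20 methyls; oxidation with retention sets C5–H α (trans ring fusion) and C6–OH α.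

Step 12
Reactants: 18 C6 alcohol
Product: 19 methyl 6α-(tert-butyldimethylsilyloxy)-18-(triethylsilyloxy)-12,13,14,15,16-pentanorlabd-8-en-11-oate
Conditions: TBSOTf, 2,6-lutidine, CH2Cl2, −78 → 0 °C
Reagents that add atoms: tert-butyldimethylsilyl triflate, CC(C)(C)[Si](C)(C)OS(=O)(=O)C(F)(F)F
Why: Silyl triflate silylation of the hindered secondary alcohol masks C6–O through the oxidation, olefination and acylation steps and keeps it distinguishable from C18–O.

Step 13
Reactants: 19 conjugated ester
Product: 21 methyl 6α-(tert-butyldimethylsilyloxy)-18-(triethylsilyloxy)-12,13,14,15,16-pentanorlabd-8(17)-en-11-oate (9α-H), via photodienol 20 (not isolated)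
Conditions: hν (254 nm, quartz), 1,2-dimethylimidazole (cat.), hexane, 20 °C
Reagents that add atoms: none
Why: Photodeconjugation of an α,β-unsaturated ester: the excited carbonyl abstracts hydrogen from C17, the only γ-carbon held cis to the ester on the ring-locked C8=C9 (1,5-hydrogen shift), and the dienol is ketonised by base-mediated protonation at C9 from the α face, anti to the axial C20 methyl, which places the ester equatorial and sets C9–H α.

Step 14
Reactants: 21 deconjugated ester
Product: 22 6α-(tert-butyldimethylsilyloxy)-18-(triethylsilyloxy)-12,13,14,15,16-pentanorlabd-8(17)-en-11-ol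
Conditions: LiAlH4, THF, 0 °C
Reagents that add atoms: none
Why: Hydride reduction of the ester to the primary alcohol; the silyl ethers and the isolated alkene are inert and C9 is not enolised.

Step 15
Reactants: 22 C11 alcohol
Product: 23 6α-(tert-butyldimethylsilyloxy)-18-(triethylsilyloxy)-12,13,14,15,16-pentanorlabd-8(17)-en-11-al
Conditions: Dess–Martin periodinane, NaHCO3, CH2Cl2, 0 °C
Reagents that add atoms: none
Why: Dess–Martin oxidation under buffered, non-basic conditions should give the β,γ-unsaturated aldehyde without epimerising C9 or moving the C8=C17 alkene; the aldehyde is used without chromatography.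

Step 16
Reactants: 23 C11 aldehyde
Product: 24 6α-(tert-butyldimethylsilyloxy)-18-(triethylsilyloxy)-13,14,15,16-tetranorlabda-8(17),11-diene
Conditions: Ph3PCH3Br, KN(SiMe3)2, THF, 0 °C; then 23, −78 → 0 °C
Reagents that add atoms: methyltriphenylphosphonium bromide, C[P+](c1ccccc1)(c1ccccc1)c1ccccc1.[Br-]
Why: Wittig methylenation: addition of the unstabilised ylide at low temperature should outpace enolisation of the α-branched aldehyde, so C9 keeps its configuration and C12 arrives as a vinyl CH2.

Step 17
Reactants: 12 but-2-ynoic acid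
Product: 25 (Z)-3-iodobut-2-enoic acid
Conditions: NaI, AcOH, 110 °C
Reagents that add atoms: sodium iodide, [Na+].[I-]
Why: Hydroiodination of the ynoic acid by conjugate addition of iodide and anti protonation gives the (Z)-β-iodo acid (iodine cis to the carboxyl), which fixes the later alkene geometry.

Step 18
Reactants: 25 (Z)-3-iodobut-2-enoic acid
Product: 26 2-(trimethylsilyl)ethyl (Z)-3-iodobut-2-enoate
Conditions: 2-(trimethylsilyl)ethanol, DCC, DMAP (cat.), CH2Cl2, 0 °C
Reagents that add atoms: 2-(trimethylsilyl)ethanol, C[Si](C)(C)CCO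
Why: Steglich esterification gives an ester that survives the cross-coupling and is later cleaved by fluoride without touching a benzoate.

Step 19
Reactants: 24 C11=C12 vinyl compound; 26 (Z)-iodoenoate
Product: 28 2-(trimethylsilyl)ethyl (13Z)-6α-(tert-butyldimethylsilyloxy)-18-(triethylsilyloxy)labda-8(17),13-dien-15-oate, via C12 disiamylborane 27 (not isolated)
Conditions: disiamylborane (BH3·THF + 2-methylbut-2-ene), THF, 0 °C → rt; then 26, PdCl2(dppf) (5 mol%), K3PO4 (3 M aq.), DMF, 50 °C
Reagents that add atoms: none
Why: Hydroboration then B-alkyl Suzuki–Miyaura coupling: the bulky dialkylborane should select the monosubstituted C11=C12 over the 1,1-disubstituted C8=C17 and place boron on C12, and the primary alkyl group is transferred to the alkenyl iodide with retention of geometry, giving the (Z)-enoate with C12 cis to the ester.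

Step 20
Reactants: 28 bis-silyl ether
Product: 29 2-(trimethylsilyl)ethyl (13Z)-6α-(tert-butyldimethylsilyloxy)-18-hydroxylabda-8(17),13-dien-15-oate
Conditions: PPTS, MeOH/CH2Cl2, 0 °C
Reagents that add atoms: none
Why: Acid-catalysed methanolysis (selective desilylation) removes the primary triethylsilyl ether much faster than the hindered secondary tert-butyldimethylsilyl ether; the ester and the alkenes are unaffected.

Step 21
Reactants: 29 C18 alcohol
Product: 30 2-(trimethylsilyl)ethyl (13Z)-18-benzoyloxy-6α-(tert-butyldimethylsilyloxy)labda-8(17),13-dien-15-oate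
Conditions: BzCl, pyridine, DMAP (cat.), CH2Cl2, 0 °C
Reagents that add atoms: benzoyl chloride, O=C(Cl)c1ccccc1
Why: Acylation of the only free hydroxyl (benzoylation) installs the C18 benzoate.

Step 22
Reactants: 30 protected benzoate
Product: 31 (13Z)-18-benzoyloxy-6α-hydroxylabda-8(17),13-dien-15-oic acid (CNP0304840.1)
Conditions: Bu4NF, THF, 0 °C → rt; aq. NH4Cl work-up
Reagents that add atoms: none
Why: Fluoride-induced desilylation cleaves the C6 silyl ether and, by β-elimination of ethene and fluorotrimethylsilane, the 2-(trimethylsilyl)ethyl ester, releasing the C6 alcohol and the C15 acid while the benzoate, the exocyclic alkene and the (Z)-enoate should stay intact.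

**Compound list**

1 | 2,6-dimethylcyclohexanone (cis/trans mixture) | CC1CCCC(C)C1=O | starting material
2 | lithium 2,6-dimethylcyclohex-1-en-1-olate | [Li+].[O-]C1=C(C)CCCC1C | intermediate (not isolated)
3 | allyl 2,6-dimethylcyclohex-1-en-1-yl carbonate (racemic) | C=CCOC(=O)OC1=C(C)CCCC1C | intermediate
4 | (2S)-2-allyl-2,6-dimethylcyclohexanone (C6 epimers) | O=C1[C@](C)(CC=C)CCCC1C | intermediate
5 | (2S)-2,6-dimethyl-2-[(E)-prop-1-en-1-yl]cyclohexanone (C6 epimers) | O=C1[C@](C)(/C=C/C)CCCC1C | intermediate
6 | potassium (6S)-2,6-dimethyl-6-[(E)-prop-1-en-1-yl]cyclohex-1-en-1-olate | CC1=C([O-])[C@](C)(/C=C/C)CCC1.[K+] | intermediate (not isolated)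
7 | (6S)-2,6-dimethyl-6-[(E)-prop-1-en-1-yl]cyclohex-1-en-1-yl trifluoromethanesulfonate | CC1=C(OS(=O)(=O)C(F)(F)F)[C@](C)(/C=C/C)CCC1 | intermediate
8 | ozonide (3-methyl-1,2,4-trioxolan-5-yl in place of the propenyl group of 7; quaternary centre unchanged) | CC1OOC(O1)[C@]2(C)CCCC(C)=C2OS(=O)(=O)C(F)(F)F | intermediate (not isolated)
9 | (6S)-6-(hydroxymethyl)-2,6-dimethylcyclohex-1-en-1-yl trifluoromethanesulfonate | CC1=C(OS(=O)(=O)C(F)(F)F)[C@](C)(CO)CCC1 | intermediate
10 | potassium vinyltrifluoroborate | C=C[B-](F)(F)F.[K+] | starting material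
11 | [(1R)-1,3-dimethyl-2-vinylcyclohex-2-en-1-yl]methanol | CC1=C(C=C)[C@](C)(CO)CCC1 | intermediate
12 | but-2-ynoic acid | CC#CC(=O)O | starting material
13 | [(1R)-1,3-dimethyl-2-vinylcyclohex-2-en-1-yl]methyl but-2-ynoate | CC#CC(=O)OC[C@]1(C)CCCC(C)=C1C=C | intermediate
14 | tricyclic lactone (18→11 lactone of 18-hydroxy-12,13,14,15,16-pentanorlabda-5,8-dien-11-oic acid; C19 and C20 β) | CC1=C2C(=O)OC[C@]3(C)CCC[C@@]2(C)C3=CC1 | intermediate
15 | methyl 18-hydroxy-12,13,14,15,16-pentanorlabda-5,8-dien-11-oate | COC(=O)C1=C(C)CC=C2[C@](C)(CO)CCC[C@]12C | intermediate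
16 | methyl 18-(triethylsilyloxy)-12,13,14,15,16-pentanorlabda-5,8-dien-11-oate | COC(=O)C1=C(C)CC=C2[C@](C)(CO[Si](CC)(CC)CC)CCC[C@]12C | intermediate
17 | C6α alkylborane from 16 (5α-H, 6α-BH2) | COC(=O)C1=C(C)C[C@H](B)[C@H]2[C@](C)(CO[Si](CC)(CC)CC)CCC[C@]12C | intermediate (not isolated)
18 | methyl 6α-hydroxy-18-(triethylsilyloxy)-12,13,14,15,16-pentanorlabd-8-en-11-oate (5α-H) | COC(=O)C1=C(C)C[C@H](O)[C@H]2[C@](C)(CO[Si](CC)(CC)CC)CCC[C@]12C | intermediate
19 | methyl 6α-(tert-butyldimethylsilyloxy)-18-(triethylsilyloxy)-12,13,14,15,16-pentanorlabd-8-en-11-oate | COC(=O)C1=C(C)C[C@H](O[Si](C)(C)C(C)(C)C)[C@H]2[C@](C)(CO[Si](CC)(CC)CC)CCC[C@]12C | intermediate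
20 | photodienol (ketene hemiacetal C9=C11(OH)OMe with C8=C17) | C=C1C[C@H](O[Si](C)(C)C(C)(C)C)[C@H]2[C@](C)(CO[Si](CC)(CC)CC)CCC[C@]2(C)C1=C(O)OC | intermediate (not isolated)
21 | methyl 6α-(tert-butyldimethylsilyloxy)-18-(triethylsilyloxy)-12,13,14,15,16-pentanorlabd-8(17)-en-11-oate (5α-H, 9α-H) | C=C1C[C@H](O[Si](C)(C)C(C)(C)C)[C@H]2[C@](C)(CO[Si](CC)(CC)CC)CCC[C@]2(C)[C@H]1C(=O)OC | intermediate
22 | 6α-(tert-butyldimethylsilyloxy)-18-(triethylsilyloxy)-12,13,14,15,16-pentanorlabd-8(17)-en-11-ol | C=C1C[C@H](O[Si](C)(C)C(C)(C)C)[C@H]2[C@](C)(CO[Si](CC)(CC)CC)CCC[C@]2(C)[C@H]1CO | intermediate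
23 | 6α-(tert-butyldimethylsilyloxy)-18-(triethylsilyloxy)-12,13,14,15,16-pentanorlabd-8(17)-en-11-al | C=C1C[C@H](O[Si](C)(C)C(C)(C)C)[C@H]2[C@](C)(CO[Si](CC)(CC)CC)CCC[C@]2(C)[C@H]1C=O | intermediate
24 | 6α-(tert-butyldimethylsilyloxy)-18-(triethylsilyloxy)-13,14,15,16-tetranorlabda-8(17),11-diene | C=C1C[C@H](O[Si](C)(C)C(C)(C)C)[C@H]2[C@](C)(CO[Si](CC)(CC)CC)CCC[C@]2(C)[C@H]1C=C | intermediate
25 | (Z)-3-iodobut-2-enoic acid | C/C(I)=C/C(=O)O | intermediate
26 | 2-(trimethylsilyl)ethyl (Z)-3-iodobut-2-enoate | C/C(I)=C/C(=O)OCC[Si](C)(C)C | intermediate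
27 | C12 bis(3-methylbutan-2-yl)borane from 24 | C=C1C[C@H](O[Si](C)(C)C(C)(C)C)[C@H]2[C@](C)(CO[Si](CC)(CC)CC)CCC[C@]2(C)[C@H]1CCB(C(C)C(C)C)C(C)C(C)C | intermediate (not isolated)
28 | 2-(trimethylsilyl)ethyl (13Z)-6α-(tert-butyldimethylsilyloxy)-18-(triethylsilyloxy)labda-8(17),13-dien-15-oate | C=C1C[C@H](O[Si](C)(C)C(C)(C)C)[C@H]2[C@](C)(CO[Si](CC)(CC)CC)CCC[C@]2(C)[C@H]1CC/C(C)=C\C(=O)OCC[Si](C)(C)C | intermediate
29 | 2-(trimethylsilyl)ethyl (13Z)-6α-(tert-butyldimethylsilyloxy)-18-hydroxylabda-8(17),13-dien-15-oate | C=C1C[C@H](O[Si](C)(C)C(C)(C)C)[C@H]2[C@](C)(CO)CCC[C@]2(C)[C@H]1CC/C(C)=C\C(=O)OCC[Si](C)(C)C | intermediate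
30 | 2-(trimethylsilyl)ethyl (13Z)-18-benzoyloxy-6α-(tert-butyldimethylsilyloxy)labda-8(17),13-dien-15-oate | C=C1C[C@H](O[Si](C)(C)C(C)(C)C)[C@H]2[C@](C)(COC(=O)c3ccccc3)CCC[C@]2(C)[C@H]1CC/C(C)=C\C(=O)OCC[Si](C)(C)C | intermediate
31 | (13Z)-18-benzoyloxy-6α-hydroxylabda-8(17),13-dien-15-oic acid (CNP0304840.1) | C=C1C[C@H](O)[C@H]2[C@](C)(COC(=O)c3ccccc3)CCC[C@]2(C)[C@H]1CC/C(C)=C\C(=O)O | target

**Step count**
Total: 22 steps. Longest linear sequence: 20 steps (steps 1–16 and 19–22; steps 17–18 make fragment 26).

**Steps most likely to fail**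

1. Step 8 (the step that carries the new-method label). The cycloaddition may not take place: the ester has to adopt its disfavoured rotamer, the diene is twisted out of plane, and the product holds two bridgehead alkenes, so [1,5]-hydrogen shift in the diene or oligomerisation may win. Fallback with known chemistry, setting out from 11: the alcohol is silylated (TESCl, imidazole) to the triethylsilyl ether F1, which is heated neat in a sealed tube or pressurised with methyl but-2-ynoate in a bimolecular Diels–Alder reaction, the reaction type known for 1-vinyl-2,6,6-trimethylcyclohexene and acetylenic esters. Facial selectivity at C10 then rests only on the steric difference between the two C4 substituents, so 16 would have to be separated from the C10 epimer F2. The route is rejoined at 16, without the lactone stage.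

2. Step 13. Photoenolisation may be inefficient for the twisted, tetrasubstituted chromophore, or the dienol may revert to the conjugated ester instead of being protonated at C9. Fallback from 19: ground-state deconjugation, in which LiN(iPr)2 in THF/DMPU at −78 °C removes a proton from the γ-methyl C17 that lies cis to the ester, giving the lithium dienolate F3, and kinetic protonation at the α-carbon with acetic acid at −78 °C (again from the α face) returns the route at 21.

3. Step 19. Site selectivity of the hydroboration may be lost to the C8=C17 methylene, or the hindered dialkylborane may transmetalate slowly. Fallback from 24: iridium-catalysed hydroboration with pinacolborane ([Ir(cod)Cl]2, dppm), which is selective for monosubstituted alkenes, gives the C12 pinacol boronate F4, oxidised in the same flask (NaBO3) to the C12 alcohol F5. Iodination (I2, PPh3, imidazole) gives the C12 iodide F6, zinc insertion the alkylzinc iodide F7, and Negishi coupling with 26 (Pd(PPh3)4, THF) returns the route at 28.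

**Further compounds**

F1 | step 8 | triethyl{[(1R)-1,3-dimethyl-2-vinylcyclohex-2-en-1-yl]methoxy}silane | CC1=C(C=C)[C@](C)(CO[Si](CC)(CC)CC)CCC1
F2 | step 8 | C10 epimer of 16 (C20 α) | COC(=O)C1=C(C)CC=C2[C@](C)(CO[Si](CC)(CC)CC)CCC[C@@]12C
F3 | step 13 | lithium dienolate of 19 (C8=C17, C9=C11) | C=C1C[C@H](O[Si](C)(C)C(C)(C)C)[C@H]2[C@](C)(CO[Si](CC)(CC)CC)CCC[C@]2(C)C1=C([O-])OC.[Li+]
F4 | step 19 | C12 pinacol boronate from 24 | C=C1C[C@H](O[Si](C)(C)C(C)(C)C)[C@H]2[C@](C)(CO[Si](CC)(CC)CC)CCC[C@]2(C)[C@H]1CCB1OC(C)(C)C(C)(C)O1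
F5 | step 19 | C12 alcohol (13,14,15,16-tetranorlabd-8(17)-en-12-ol, 6α-OTBS, 18-OTES) | C=C1C[C@H](O[Si](C)(C)C(C)(C)C)[C@H]2[C@](C)(CO[Si](CC)(CC)CC)CCC[C@]2(C)[C@H]1CCO
F6 | step 19 | C12 iodide | C=C1C[C@H](O[Si](C)(C)C(C)(C)C)[C@H]2[C@](C)(CO[Si](CC)(CC)CC)CCC[C@]2(C)[C@H]1CCI
F7 | step 19 | C12 alkylzinc iodide | C=C1C[C@H](O[Si](C)(C)C(C)(C)C)[C@H]2[C@](C)(CO[Si](CC)(CC)CC)CCC[C@]2(C)[C@H]1CC[Zn]I
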